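Berkazaphilone C is cut across ring B (the carbocycle C4a–C5–C6–C7–C8–C8a of the 1H-isochromen-6-one core) at C5–C6 and C8–C8a. This exploits two features: C6 (ketone) and C8 (carbinol) flank the quaternary C7 like the ester and aldehyde of a 2-methylglycerate unit, and C5 and C8a flank C4a, a latent ketone carbon. In one flask, a chelation-controlled Mukaiyama aldol (C8a to C8) and a Dieckmann-type acylation (C5 to C6) join an aldehyde ester, whose chiral-pool stereocentre C7 relays C8 and C8a, to the internal enol silane of a protected 4-hydroxybutanone. The resulting cyclohexane-1,3-dione gains C3/C4 by enol triflate coupling, and pyran ring A closes last.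

Key step: step 9

Remark: atom labels (O2, C1, C3, C4, C4a, C5–C8, C8a; ring A = pyran, ring B = carbocycle) are those of the target and are kept for all precursors. Compounds 1, 7, 10, 11 and 13 are taken as commercial.

Step 1
Reactants: 1 (S)-3-bromo-2-hydroxy-2-methylpropanoic acid
Product: 3 (R)-2,3-dihydroxy-2-methylpropanoic acid, via sodium (R)-2-methyloxirane-2-carboxylate 2 (not isolated)
Conditions: NaOH (3 equiv), H2O, 0 → 50 °C; then HCl to pH 2, evaporation
Reagents that add atoms: sodium hydroxide, [Na+].[OH-]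
Why: Williamson closure of the bromohydrin to the glycidate and SN2 opening by hydroxide at the unhindered CH2 terminus never break the C2–O bond, so the stereocentre is retained (the descriptor changes from S to R only because CH2Br outranks CO2H and CH2OH does not).

Step 2
Reactants: 3 (R)-2,3-dihydroxy-2-methylpropanoic acid
Product: 4 methyl (R)-2,3-dihydroxy-2-methylpropanoate
Conditions: MeOH, H2SO4 (cat.), reflux
Reagents that add atoms: methanol, CO
Why: Fischer esterification; the quaternary stereocentre cannot epimerise.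

Step 3
Reactants: 4 methyl (R)-2,3-dihydroxy-2-methylpropanoate
Product: 5 methyl (R)-2-methyl-2,3-bis[(triethylsilyl)oxy]propanoate
Conditions: Et3SiOTf (2.5 equiv), 2,6-lutidine, CH2Cl2, −78 → 0 °C
Reagents that add atoms: triethylsilyl trifluoromethanesulfonate, CC[Si](CC)(CC)OS(=O)(=O)C(F)(F)F
Why: Silyl triflate silylation is strong enough for the tertiary α-hydroxy ester oxygen as well as the primary one.

Step 4
Reactants: 5 methyl (R)-2-methyl-2,3-bis[(triethylsilyl)oxy]propanoate
Product: 6 methyl (R)-2-methyl-3-oxo-2-[(triethylsilyl)oxy]propanoate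
Conditions: (COCl)2, DMSO, CH2Cl2, −78 → −40 °C; then Et3N, → 0 °C
Reagents that add atoms: none
Why: Swern conditions cleave and oxidise a primary triethylsilyl ether directly to the aldehyde while the tertiary one survives (oxidative deprotection under Swern oxidation); the aldehyde is non-enolisable, so C7 is safe.

Step 5
Reactants: 7 4-hydroxybutan-2-one
Product: 8 4-[(tert-butyldimethylsilyl)oxy]butan-2-one
Conditions: TBSCl, imidazole, CH2Cl2, 0 °C → rt
Reagents that add atoms: tert-butyldimethylsilyl chloride, CC(C)(C)[Si](C)(C)Cl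
Why: Standard silylation of a primary alcohol.

Step 6
Reactants: 8 4-[(tert-butyldimethylsilyl)oxy]butan-2-one
Product: 9 (Z)-1-[(tert-butyldimethylsilyl)oxy]-3-[(trimethylsilyl)oxy]but-2-ene
Conditions: Me3SiCl, NaI, Et3N, MeCN, 0 °C → rt; distillation
Reagents that add atoms: chlorotrimethylsilane, C[Si](C)(C)Cl
Why: Iodotrimethylsilane formed in situ with Et3N silylates under equilibrating conditions, which should favour the more substituted internal enol silane, mainly as the Z isomer (thermodynamic enol silane formation).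

Step 7
Reactants: 10 (E)-1-bromoprop-1-ene; 11 ethynyltrimethylsilane
Product: 12 trimethyl[(3E)-pent-3-en-1-yn-1-yl]silane
Conditions: PdCl2(PPh3)2 (2 mol %), CuI (4 mol %), Et3N, THF, 0 °C → rt
Reagents that add atoms: none
Why: Sonogashira coupling of a vinyl bromide proceeds with retention of the E geometry.

Step 8
Reactants: 13 orsellinic acid
Product: 14 tert-butyldimethylsilyl 2,4-bis[(tert-butyldimethylsilyl)oxy]-6-methylbenzoate
Conditions: TBSCl (3.5 equiv), imidazole, DMF, rt
Reagents that add atoms: tert-butyldimethylsilyl chloride, CC(C)(C)[Si](C)(C)Cl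
Why: Exhaustive silylation gives the bis(silyl ether) silyl ester, from which the acid chloride can be made without acid.

Step 9
Reactants: 6 methyl (R)-2-methyl-3-oxo-2-[(triethylsilyl)oxy]propanoate; 9 (Z)-1-[(tert-butyldimethylsilyl)oxy]-3-[(trimethylsilyl)oxy]but-2-ene
Product: 16 (4R,5R,6R)-4-{[(tert-butyldimethylsilyl)oxy]methyl}-5-hydroxy-6-methyl-6-[(triethylsilyl)oxy]cyclohexane-1,3-dione, via aldol adduct 15 (not isolated)
Conditions: 6, MgBr2·OEt2 (2 equiv), CH2Cl2, −78 °C; add 9, −78 → 0 °C; then LiN(SiMe3)2 (4 equiv), THF, −78 → 0 °C; aq. NH4Cl/HCl to pH 3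
Reagents that add atoms: none
Why: MgBr2 binds the aldehyde and ester carbonyls of 6 in a six-membered chelate, the internal enol silane 9 adds to the activated aldehyde (Mukaiyama aldol, C8–C8a), and after addition of base the methyl ketone so created is enolised at C5 and acylated by the C6 ester with loss of methoxide (Dieckmann-type Claisen cyclisation, C5–C6), the stabilised diketonate being the thermodynamic sink. The closest known types are the chelation-controlled Mukaiyama aldol and the base-induced cyclisation of 5-oxo esters to cyclohexane-1,3-diones, here run consecutively in one flask. Ring B closes in a 6-(enolendo)-exo-trig mode. C8 is controlled by C7: within the chelate the nucleophile should enter anti to the C7–OSiEt3 bond (Felkin–Anh), between the methyl group and the chelated ester, which puts O8 cis to O7; C8a is controlled by the Z enol silane through an antiperiplanar open transition state with CH2OTBS next to the aldehyde hydrogen (syn aldol), which puts C1 trans to O8. The step needs C8a (not C5) to attack the aldehyde, secured by the regiodefined enol silane, and C5 (not C8a) to be deprotonated afterwards, secured by kinetic methyl deprotonation and by the fact that only C5 attack on the ester gives a six-membered ring.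

Step 10
Reactants: 16 (4R,5R,6R)-4-{[(tert-butyldimethylsilyl)oxy]methyl}-5-hydroxy-6-methyl-6-[(triethylsilyl)oxy]cyclohexane-1,3-dione
Product: 17 (4R,5R,6R)-6-{[(tert-butyldimethylsilyl)oxy]methyl}-5-hydroxy-4-methyl-3-oxo-4-[(triethylsilyl)oxy]cyclohex-1-en-1-yl trifluoromethanesulfonate
Conditions: PhNTf2, Et3N, DMAP (cat.), CH2Cl2, 0 °C → rt
Reagents that add atoms: N-phenylbis(trifluoromethanesulfonimide), O=S(=O)(N(c1ccccc1)S(=O)(=O)C(F)(F)F)C(F)(F)F
Why: Et3N deprotonates the acidic enolised dione but not the C8 alcohol, and the enolate should be sulfonylated (enol triflate formation) at the less hindered C4a oxygen, remote from the quaternary C7, as in O-functionalisation of 4,4-disubstituted cyclohexane-1,3-diones.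

Step 11
Reactants: 17 (4R,5R,6R)-6-{[(tert-butyldimethylsilyl)oxy]methyl}-5-hydroxy-4-methyl-3-oxo-4-[(triethylsilyl)oxy]cyclohex-1-en-1-yl trifluoromethanesulfonate; 12 trimethyl[(3E)-pent-3-en-1-yn-1-yl]silane
Product: 19 (4R,5R,6R)-4-{[(tert-butyldimethylsilyl)oxy]methyl}-5-hydroxy-6-methyl-3-[(3E)-pent-3-en-1-yn-1-yl]-6-[(triethylsilyl)oxy]cyclohex-2-en-1-one, via (E)-pent-3-en-1-yne 18 (not isolated)
Conditions: 12 (1.3 equiv), Bu4NF (1.2 equiv), THF, 0 °C; then 17, Pd(PPh3)4 (5 mol %), CuI (10 mol %), Et3N, THF, 0 °C → rt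
Reagents that add atoms: none
Why: Fluoride unmasks the terminal enyne, which undergoes Sonogashira coupling with the β-triflyloxy enone (a vinylogous acyl triflate that adds readily to zerovalent palladium) with retention of both double bond geometries.

Step 12
Reactants: 19 (4R,5R,6R)-4-{[(tert-butyldimethylsilyl)oxy]methyl}-5-hydroxy-6-methyl-3-[(3E)-pent-3-en-1-yn-1-yl]-6-[(triethylsilyl)oxy]cyclohex-2-en-1-one; 14 tert-butyldimethylsilyl 2,4-bis[(tert-butyldimethylsilyl)oxy]-6-methylbenzoate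
Product: 21 (1R,2R,6R)-2-{[(tert-butyldimethylsilyl)oxy]methyl}-6-methyl-5-oxo-3-[(3E)-pent-3-en-1-yn-1-yl]-6-[(triethylsilyl)oxy]cyclohex-3-en-1-yl 2,4-bis[(tert-butyldimethylsilyl)oxy]-6-methylbenzoate, via acid chloride 20 (not isolated)
Conditions: 14, (COCl)2, DMF (cat.), CH2Cl2, 0 °C → rt, concentrate; then 19, DMAP, Et3N, CH2Cl2, rt → 40 °C
Reagents that add atoms: none
Why: Oxalyl chloride/DMF converts the silyl ester into the acid chloride without free acid, and DMAP-mediated acyl transfer esterifies the only free hydroxyl, the secondary C8–OH, with retention at C8.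

Step 13
Reactants: 21 (1R,2R,6R)-2-{[(tert-butyldimethylsilyl)oxy]methyl}-6-methyl-5-oxo-3-[(3E)-pent-3-en-1-yn-1-yl]-6-[(triethylsilyl)oxy]cyclohex-3-en-1-yl 2,4-bis[(tert-butyldimethylsilyl)oxy]-6-methylbenzoate
Product: 22 (1R,2R,6R)-6-hydroxy-2-(hydroxymethyl)-6-methyl-5-oxo-3-[(3E)-pent-3-en-1-yn-1-yl]cyclohex-3-en-1-yl 2,4-dihydroxy-6-methylbenzoate
Conditions: Bu4NF, AcOH (1:1, excess), THF, 0 °C → rt
Reagents that add atoms: none
Why: Acetic acid-buffered fluoride desilylation removes the alkyl TBS, the tertiary TES and both aryl TBS groups near neutrality, which should protect the β-acyloxy ynenone from elimination and acyl migration.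

Step 14
Reactants: 22 (1R,2R,6R)-6-hydroxy-2-(hydroxymethyl)-6-methyl-5-oxo-3-[(3E)-pent-3-en-1-yn-1-yl]cyclohex-3-en-1-yl 2,4-dihydroxy-6-methylbenzoate
Product: 23 berkazaphilone C
Conditions: Ph3PAuNTf2 (5 mol %), CH2Cl2, rt
Reagents that add atoms: none
Why: Gold-catalysed 6-endo-dig hydroalkoxylation (alkynol cycloisomerisation): the primary C1–OH adds to C3, the δ-carbon of the ynenone, and protodeauration places hydrogen on C4; the ring B enone geometry keeps the C6 carbonyl away from the alkyne and no stereocentre is touched.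

Compound list
1 | (S)-3-bromo-2-hydroxy-2-methylpropanoic acid | OC(=O)[C@](C)(O)CBr | starting material
2 | sodium (R)-2-methyloxirane-2-carboxylate (not isolated) | [Na+].[O-]C(=O)[C@]1(C)OC1 | intermediate
3 | (R)-2,3-dihydroxy-2-methylpropanoic acid | OC(=O)[C@](C)(O)CO | intermediate
4 | methyl (R)-2,3-dihydroxy-2-methylpropanoate | COC(=O)[C@](C)(O)CO | intermediate
5 | methyl (R)-2-methyl-2,3-bis[(triethylsilyl)oxy]propanoate | COC(=O)[C@](C)(O[Si](CC)(CC)CC)CO[Si](CC)(CC)CC | intermediate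
6 | methyl (R)-2-methyl-3-oxo-2-[(triethylsilyl)oxy]propanoate | COC(=O)[C@](C)(O[Si](CC)(CC)CC)C=O | intermediate
7 | 4-hydroxybutan-2-one | CC(=O)CCO | starting material
8 | 4-[(tert-butyldimethylsilyl)oxy]butan-2-one | CC(=O)CCO[Si](C)(C)C(C)(C)C | intermediate
9 | (Z)-1-[(tert-butyldimethylsilyl)oxy]-3-[(trimethylsilyl)oxy]but-2-ene | C/C(O[Si](C)(C)C)=C/CO[Si](C)(C)C(C)(C)C | intermediate
10 | (E)-1-bromoprop-1-ene | C/C=C/Br | starting material
11 | ethynyltrimethylsilane | C#C[Si](C)(C)C | starting material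
12 | trimethyl[(3E)-pent-3-en-1-yn-1-yl]silane | C/C=C/C#C[Si](C)(C)C | intermediate
13 | orsellinic acid (2,4-dihydroxy-6-methylbenzoic acid) | Cc1cc(O)cc(O)c1C(=O)O | starting material
14 | tert-butyldimethylsilyl 2,4-bis[(tert-butyldimethylsilyl)oxy]-6-methylbenzoate | Cc1cc(O[Si](C)(C)C(C)(C)C)cc(O[Si](C)(C)C(C)(C)C)c1C(=O)O[Si](C)(C)C(C)(C)C | intermediate
15 | methyl (2R,3R,4R)-4-{[(tert-butyldimethylsilyl)oxy]methyl}-3-hydroxy-2-methyl-5-oxo-2-[(triethylsilyl)oxy]hexanoate (aldol adduct, held as its magnesium alkoxide, not isolated) | COC(=O)[C@](C)(O[Si](CC)(CC)CC)[C@H](O)[C@@H](CO[Si](C)(C)C(C)(C)C)C(C)=O | intermediate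
16 | (4R,5R,6R)-4-{[(tert-butyldimethylsilyl)oxy]methyl}-5-hydroxy-6-methyl-6-[(triethylsilyl)oxy]cyclohexane-1,3-dione | O=C1CC(=O)[C@](C)(O[Si](CC)(CC)CC)[C@H](O)[C@H]1CO[Si](C)(C)C(C)(C)C | intermediate
17 | (4R,5R,6R)-6-{[(tert-butyldimethylsilyl)oxy]methyl}-5-hydroxy-4-methyl-3-oxo-4-[(triethylsilyl)oxy]cyclohex-1-en-1-yl trifluoromethanesulfonate | FC(F)(F)S(=O)(=O)OC1=CC(=O)[C@](C)(O[Si](CC)(CC)CC)[C@H](O)[C@H]1CO[Si](C)(C)C(C)(C)C | intermediate
18 | (E)-pent-3-en-1-yne (not isolated) | C/C=C/C#C | intermediate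
19 | (4R,5R,6R)-4-{[(tert-butyldimethylsilyl)oxy]methyl}-5-hydroxy-6-methyl-3-[(3E)-pent-3-en-1-yn-1-yl]-6-[(triethylsilyl)oxy]cyclohex-2-en-1-one | C/C=C/C#CC1=CC(=O)[C@](C)(O[Si](CC)(CC)CC)[C@H](O)[C@H]1CO[Si](C)(C)C(C)(C)C | intermediate
20 | 2,4-bis[(tert-butyldimethylsilyl)oxy]-6-methylbenzoyl chloride (not isolated) | Cc1cc(O[Si](C)(C)C(C)(C)C)cc(O[Si](C)(C)C(C)(C)C)c1C(Cl)=O | intermediate
21 | (1R,2R,6R)-2-{[(tert-butyldimethylsilyl)oxy]methyl}-6-methyl-5-oxo-3-[(3E)-pent-3-en-1-yn-1-yl]-6-[(triethylsilyl)oxy]cyclohex-3-en-1-yl 2,4-bis[(tert-butyldimethylsilyl)oxy]-6-methylbenzoate | C/C=C/C#CC1=CC(=O)[C@](C)(O[Si](CC)(CC)CC)[C@H](OC(=O)c2c(C)cc(O[Si](C)(C)C(C)(C)C)cc2O[Si](C)(C)C(C)(C)C)[C@H]1CO[Si](C)(C)C(C)(C)C | intermediate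
22 | (1R,2R,6R)-6-hydroxy-2-(hydroxymethyl)-6-methyl-5-oxo-3-[(3E)-pent-3-en-1-yn-1-yl]cyclohex-3-en-1-yl 2,4-dihydroxy-6-methylbenzoate | C/C=C/C#CC1=CC(=O)[C@](C)(O)[C@H](OC(=O)c2c(C)cc(O)cc2O)[C@H]1CO | intermediate
23 | berkazaphilone C, (7R,8R,8aR)-7-hydroxy-7-methyl-6-oxo-3-[(1E)-prop-1-en-1-yl]-6,7,8,8a-tetrahydro-1H-isochromen-8-yl 2,4-dihydroxy-6-methylbenzoate | C/C=C/C1=CC2=CC(=O)[C@](C)(O)[C@H](OC(=O)c3c(C)cc(O)cc3O)[C@H]2CO1 | target

Total step count: 14. Longest linear sequence: 10 steps (steps 1–4, then 9–14).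

Steps most likely to fail

1. Step 9. Several processes may go wrong. Chelation may be too weak, so that the enol silane takes the other aldehyde face. The allylic silyl ether of 9 may ionise or β-eliminate, or its regiochemical purity may erode. Retro-aldol cleavage may outrun the base-induced ring closure. Fallback, setting out from 6 and returning at 16: the C1 carbon is introduced after the annulation. Aldehyde 6 is combined with commercial 2-(trimethylsilyloxy)propene under the same MgBr2·OEt2, then LiN(SiMe3)2 sequence to give (4R,5R)-5-hydroxy-4-methyl-4-[(triethylsilyl)oxy]cyclohexane-1,3-dione F1. Its trianion (LiN(iPr)2, 3.3 equiv, THF/HMPA, −78 °C) is hydroxymethylated at C8a with monomeric formaldehyde, anti to the C8 alkoxide, to give (4R,5R,6R)-5-hydroxy-4-(hydroxymethyl)-6-methyl-6-[(triethylsilyl)oxy]cyclohexane-1,3-dione F2. Selective silylation of the primary hydroxyl (TBSCl, imidazole) returns to 16.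

2. Step 12. Acyl transfer between a hindered secondary alcohol and a di-ortho-substituted aroyl chloride may be slow, which would let base-mediated conjugate addition of the C8 hydroxyl to the ynenone, or elimination, compete. Fallback, setting out from 19 and returning at 23: ring A is closed first and the ester is made by alkoxide transacylation. Desilylation of 19 (Bu4NF/AcOH) gives (4R,5R,6R)-5,6-dihydroxy-4-(hydroxymethyl)-6-methyl-3-[(3E)-pent-3-en-1-yn-1-yl]cyclohex-2-en-1-one F5. Gold catalysis (Ph3PAuNTf2) closes the pyran through the more accessible primary hydroxyl to (7R,8R,8aR)-7,8-dihydroxy-7-methyl-3-[(1E)-prop-1-en-1-yl]-1,7,8,8a-tetrahydro-6H-isochromen-6-one F6. Separately, 13 is converted with acetone/trifluoroacetic anhydride/trifluoroacetic acid into 7-hydroxy-2,2,5-trimethyl-4H-1,3-benzodioxin-4-one F7 and silylated to 7-[(tert-butyldimethylsilyl)oxy]-2,2,5-trimethyl-4H-1,3-benzodioxin-4-one F8. The sodium C8 alkoxide of F6 (NaN(SiMe3)2, THF, −78 → 0 °C) opens F8 to (7R,8R,8aR)-7-hydroxy-7-methyl-6-oxo-3-[(1E)-prop-1-en-1-yl]-6,7,8,8a-tetrahydro-1H-isochromen-8-yl 4-[(tert-butyldimethylsilyl)oxy]-2-hydroxy-6-methylbenzoate F9. Buffered fluoride then gives 23.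

3. Step 10. O-sulfonylation may discriminate poorly between the two enol oxygens of the dione, and the C8 hydroxyl may be sulfonylated as well. Fallback, setting out from 16 (and 12) and returning at 19: regiochemistry is set under reversible, thermodynamic conditions. Dione 16 is condensed with thiophenol (camphorsulfonic acid cat., MgSO4, CH2Cl2) at the less hindered C4a carbonyl to (4R,5R,6R)-4-{[(tert-butyldimethylsilyl)oxy]methyl}-5-hydroxy-6-methyl-3-(phenylsulfanyl)-6-[(triethylsilyl)oxy]cyclohex-2-en-1-one F3. Silane 12 is converted (MeLi·LiBr, then Bu3SnCl) into tributyl[(3E)-pent-3-en-1-yn-1-yl]stannane F4. Liebeskind–Srogl coupling of F3 with F4 (Pd2(dba)3, tri(2-furyl)phosphine, Cu(O2C-C4H3S), THF, 50 °C) gives 19.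

Further compounds
F1 | step 9 | (4R,5R)-5-hydroxy-4-methyl-4-[(triethylsilyl)oxy]cyclohexane-1,3-dione | O=C1CC(=O)[C@](C)(O[Si](CC)(CC)CC)[C@H](O)C1
F2 | step 9 | (4R,5R,6R)-5-hydroxy-4-(hydroxymethyl)-6-methyl-6-[(triethylsilyl)oxy]cyclohexane-1,3-dione | O=C1CC(=O)[C@](C)(O[Si](CC)(CC)CC)[C@H](O)[C@H]1CO
F3 | step 10 | (4R,5R,6R)-4-{[(tert-butyldimethylsilyl)oxy]methyl}-5-hydroxy-6-methyl-3-(phenylsulfanyl)-6-[(triethylsilyl)oxy]cyclohex-2-en-1-one | c1ccccc1SC1=CC(=O)[C@](C)(O[Si](CC)(CC)CC)[C@H](O)[C@H]1CO[Si](C)(C)C(C)(C)C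
F4 | step 10 | tributyl[(3E)-pent-3-en-1-yn-1-yl]stannane | C/C=C/C#C[Sn](CCCC)(CCCC)CCCC
F5 | step 12 | (4R,5R,6R)-5,6-dihydroxy-4-(hydroxymethyl)-6-methyl-3-[(3E)-pent-3-en-1-yn-1-yl]cyclohex-2-en-1-one | C/C=C/C#CC1=CC(=O)[C@](C)(O)[C@H](O)[C@H]1CO
F6 | step 12 | (7R,8R,8aR)-7,8-dihydroxy-7-methyl-3-[(1E)-prop-1-en-1-yl]-1,7,8,8a-tetrahydro-6H-isochromen-6-one | C/C=C/C1=CC2=CC(=O)[C@](C)(O)[C@H](O)[C@H]2CO1
F7 | step 12 | 7-hydroxy-2,2,5-trimethyl-4H-1,3-benzodioxin-4-one | Cc1cc(O)cc2OC(C)(C)OC(=O)c12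
F8 | step 12 | 7-[(tert-butyldimethylsilyl)oxy]-2,2,5-trimethyl-4H-1,3-benzodioxin-4-one | Cc1cc(O[Si](C)(C)C(C)(C)C)cc2OC(C)(C)OC(=O)c12
F9 | step 12 | (7R,8R,8aR)-7-hydroxy-7-methyl-6-oxo-3-[(1E)-prop-1-en-1-yl]-6,7,8,8a-tetrahydro-1H-isochromen-8-yl 4-[(tert-butyldimethylsilyl)oxy]-2-hydroxy-6-methylbenzoate | C/C=C/C1=CC2=CC(=O)[C@](C)(O)[C@H](OC(=O)c3c(C)cc(O[Si](C)(C)C(C)(C)C)cc3O)[C@H]2CO1
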